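(The readings are simulated on assumed constants; scatter was added.)

A one-step world, L + Q giving J with one Q per L, asks of the birch flask, charged with Q at 1.32 times L, that L fall to nothing. The readings refuse it.

in all of them: L 0.50 M
- birch: Q 0.66 M; run made earlier
- elm: Q 0.68 M; run made earlier
- south-west: Q 0.450 M; time 10 d
- north-east: Q 0.590 M; time 10 d

- birch (time / d: L / %, J / %): 1.04: 37, 48; 2.08: 30, 58; 3.00: 27, 60; 4.00: 28, 64; 5.00: 23, 66; 6.00: 26, 65; 8.00: 25, 70
- elm (time / d: L / %, J / %): 1.04: 38, 53; 2.08: 30, 62; 3.00: 26, 63; 4.00: 31, 67; 5.00: 26, 68; 6.00: 21, 67; 8.00: 24, 69

(each reading ± 2 percentage points)

- what has gone from L into another species counts as reacted, even if it can come back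

* part of the L that has reacted at the end, south-west
* part of the L that has reacted at the end, north-east
* what raising the concentration of Q from its lowest to its highest value here does to the part of the L that has reacted (changes below 5 percentage points count as none) (no change / it rises / it falls)

In the first instants L goes fast: by 1.04 d the birch flask holds L at 37% and J at 48% of the L charged. In the middle the pace drops, and by 3.00 d birch J stands at 60%. From 5.00 d on, the birch and elm runs sit on a plateau, with mean J 67.5% and mean L 24.2%. Q is not read, and Q is what is about to matter.

A reckoning made here, apart from the forecast, takes the plateau as the end of Q, not as a balance. The two runs give 1.99 as the Q price, the charged Q divided by the J on the plateau. The side share, what lies in neither L nor J per L on the plateau, reads 0.345. The first round gives J from the price: 45.3% at south-west and 59.4% at north-east. The second round puts that back, dividing what is not J by one plus the side share to give the L left, and gives 59.4% and 69.8% reacted, a rise of 10 percentage points.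

The forecast, reading a reversible step with a constant near 10 per molar, gives 60% and 71%, with the trend it rises, and adds: “Ten days should be close to equilibrium.” The two reckonings rest on different pictures of the same runs, yet stay 0.60 points and 1.2 points apart .

The flask gives 62.3% at south-west and 72.2% at north-east; with more Q, it rises, by 9.9 points.

    L + Q → D + J (k = 0.100 /M/h)
    Q + D ⇌ E, settled at all times (K = 5100 /M)
    D → X (k = 0.0420 /h)
    L ⇌ G (K = 0.350, k = 0.0330 /h)

Q, the limiting reagent, stands at 1.5% of its charge at south-west after 10.0 d, less than L at 38%. The Q price reckoned there from the Q no longer free and the J formed is 1.81, against 1.99 from the runs. A neighbour of north-east holds 0.24 M of Q; the price and side share give it 43.6% reacted, and that flask gives 46.7%.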